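## Retrosynthetic overview
1. Target ⇒ cleave two pivalate masks (3-O, 4'-O) and disconnect the 7-O-prenyl ether (chelation-controlled Williamson) ⇒ limocitrin 3,4'-dipivalate.
2. Key disconnection, C5–OH ⇒ C5–H: a late carbonyl-directed, Ru-catalysed C–H hydroxylation of a 5-deoxyflavonol. This replaces carrying a tetra-oxygenated ring A through a chalcone/Algar–Flynn–Oyamada or Baker–Venkataraman sequence.
3. Ring C ⇒ one thermal [3+3] condensation (Mentzer type) of mirror-symmetric 2-methoxyresorcinol with a 2-acyloxy-3-keto ester. It forms C4–C4a and O1–C2, so there is no 6- versus 8-methoxy ambiguity.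
4. Keto ester ⇒ Chan rearrangement of the glycolate ester of vanillic acid (forms C2–C3, with the 3-oxygen already in place) ⇒ vanillic acid + ethyl bromoacetate.
5. Ring order: rings A and B are bought. Ring C is the only ring made (step 4), and the last ring A oxygen is added after it (step 5).

Assumption: the target SMILES holds no stereocentre and no E/Z double bond (the prenyl alkene carries two methyl groups), so it is achiral and "single enantiomer" needs no action. The racemic centre of three early intermediates vanishes when ring C aromatises.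

## Route

Step 1
Reactants: 1 vanillic acid (4-hydroxy-3-methoxybenzoic acid); 2 ethyl bromoacetate
Product: 3 2-ethoxy-2-oxoethyl 4-hydroxy-3-methoxybenzoate
Conditions: KHCO3 (1.1 equiv), DMF, rt, 12 h
Reagents that add atoms: none
Why: SN2 O-alkylation of a carboxylate, in which hydrogencarbonate deprotonates only the acid (pKa about 4.5) and not the guaiacol OH (pKa about 9.5), so the primary alpha-bromo ester is attacked by the carboxylate alone and no stereocentre is formed.

Step 2
Reactants: 3 2-ethoxy-2-oxoethyl 4-hydroxy-3-methoxybenzoate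
Product: 4 2-ethoxy-2-oxoethyl 3-methoxy-4-(pivaloyloxy)benzoate
Conditions: tBuCOCl (1.2 equiv), K2CO3 (1.5 equiv), acetone, 0 °C to rt
Reagents that add atoms: pivaloyl chloride, CC(C)(C)C(=O)Cl
Why: Phenol O-acylation under anhydrous carbonate, with the hindered pivalate chosen because it must withstand amide base, 240 °C and hot CF3CO2H yet leave with methoxide without harm to a prenyl ether.

Step 3
Reactants: 4 2-ethoxy-2-oxoethyl 3-methoxy-4-(pivaloyloxy)benzoate
Product: 6 ethyl 3-[3-methoxy-4-(pivaloyloxy)phenyl]-3-oxo-2-(pivaloyloxy)propanoate (racemic), via hydroxy ketoester 5 (not isolated)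
Conditions: LiN(iPr)2 (commercial solution, 2.2 equiv), THF, −78 to −30 °C; tBuCO2H (2.3 equiv), −78 °C; tBuCOCl (2.5 equiv), pyridine (3 equiv), DMAP (0.2 equiv), −78 °C to rt
Reagents that add atoms: pivaloyl chloride, CC(C)(C)C(=O)Cl
Why: Chan rearrangement (base-induced 1,2 O-to-C acyl shift of an alpha-acyloxy acetate) makes the future C2–C3 bond with the 3-oxygen already attached, the pivalic acid quench keeps pivaloyl as the only acyl source when the labile carbinol 5 is capped in the same flask, and the one new stereocentre is racemic and is erased in step 4.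

Step 4
Reactants: 6 ethyl 3-[3-methoxy-4-(pivaloyloxy)phenyl]-3-oxo-2-(pivaloyloxy)propanoate; 7 2-methoxyresorcinol (2-methoxybenzene-1,3-diol)
Product: 10 7-hydroxy-8-methoxy-2-[3-methoxy-4-(pivaloyloxy)phenyl]-4-oxo-4H-chromen-3-yl pivalate, via aroylketene 8 (not isolated), via hydroxyaryl diketone 9 (not isolated)
Conditions: 7 (3 equiv), Ph2O, 240 °C, Ar, 30 min, EtOH and H2O distilled off
Reagents that add atoms: none
Why: Proposed new method: this extends the Mentzer thermal chromone synthesis (closest known type: phenol plus beta-keto ester near 240 °C without catalyst, best known for phloroglucinol) to an alpha-acyloxy keto ester and a resorcinol, in which loss of EtOH gives aroylketene 8, this acylates the mirror-symmetric diol at its only activated carbon (ortho to one OH, para to the other) to give 9, the adjacent OH cyclodehydrates to close ring C with 8-OMe and 7-OH fixed by symmetry, the acid-free medium avoids the Pechmann coumarin pathway, and the racemic centre disappears on aromatisation.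

Step 5
Reactants: 10 7-hydroxy-8-methoxy-2-[3-methoxy-4-(pivaloyloxy)phenyl]-4-oxo-4H-chromen-3-yl pivalate
Product: 13 5,7-dihydroxy-8-methoxy-2-[3-methoxy-4-(pivaloyloxy)phenyl]-4-oxo-4H-chromen-3-yl pivalate (limocitrin 3,4'-dipivalate), via 7-trifluoroacetate 11 (not isolated), via 5,7-bis(trifluoroacetate) 12 (not isolated)
Conditions: [RuCl2(p-cymene)]2 (5 mol%), PhI(OCOCF3)2 (2 equiv), CF3CO2H/(CF3CO)2O 3:1, 80 °C, 6 h; evaporate; THF/H2O, rt
Reagents that add atoms: phenyliodine bis(trifluoroacetate), O=C(OI(OC(=O)C(F)(F)F)c1ccccc1)C(F)(F)F (source of the C5 oxygen); trifluoroacetic anhydride, O=C(OC(=O)C(F)(F)F)C(F)(F)F (its acyl groups stay only in 11 and 12)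
Why: Carbonyl-directed C–H hydroxylation by a divalent ruthenium carboxylate catalyst, a reaction type established for flavones and chromones, in which the C4 ketone oxygen places the metal on the peri C5–H (the only C–H it can reach, and one activated by the para 8-OMe), the trivalent iodine oxidant raises the metal to a higher valence state from which C–O reductive elimination gives the aryl trifluoroacetate, and the anhydride masks the 7-OH and the new 5-OH as electron-poor esters so that neither phenol is over-oxidised before water releases them while the pivalates stay.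

Step 6
Reactants: 13 5,7-dihydroxy-8-methoxy-2-[3-methoxy-4-(pivaloyloxy)phenyl]-4-oxo-4H-chromen-3-yl pivalate; 14 prenyl bromide (1-bromo-3-methylbut-2-ene)
Product: 15 5-hydroxy-8-methoxy-2-[3-methoxy-4-(pivaloyloxy)phenyl]-7-(3-methylbut-2-enyloxy)-4-oxo-4H-chromen-3-yl pivalate
Conditions: 14 (1.1 equiv), K2CO3 (1.2 equiv), acetone, 45 °C
Reagents that add atoms: none
Why: Williamson ether synthesis under chelation control, in which the 5-OH is tied up in a strong hydrogen bond to the C4 carbonyl and is far less acidic than the vinylogous-acid 7-OH, so about one equivalent of carbonate and the SN2-reactive allylic bromide give only the 7-O-ether while the hindered pivalates survive anhydrous carbonate.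

Step 7
Reactants: 15 5-hydroxy-8-methoxy-2-[3-methoxy-4-(pivaloyloxy)phenyl]-7-(3-methylbut-2-enyloxy)-4-oxo-4H-chromen-3-yl pivalate
Product: 16 3,5-dihydroxy-2-(4-hydroxy-3-methoxyphenyl)-8-methoxy-7-(3-methylbut-2-enyloxy)-4H-chromen-4-one (7-O-prenyllimocitrin; CNP0210396.0)
Conditions: NaOMe (3.5 equiv), MeOH/THF, 0 °C to rt, Ar; AcOH quench
Reagents that add atoms: none
Why: Zemplén-type transesterification, in which aryl and enol pivalates are activated esters that methoxide cleaves at or below room temperature whereas the aryl prenyl ether, both methyl ethers and the chromone ring are inert to it under argon, releasing the achiral target.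

## Compound list
1 | vanillic acid | COc1cc(C(=O)O)ccc1O | starting material
2 | ethyl bromoacetate | CCOC(=O)CBr | starting material
3 | 2-ethoxy-2-oxoethyl 4-hydroxy-3-methoxybenzoate | CCOC(=O)COC(=O)c1ccc(O)c(OC)c1 | intermediate
4 | 2-ethoxy-2-oxoethyl 3-methoxy-4-(pivaloyloxy)benzoate | CCOC(=O)COC(=O)c1ccc(OC(=O)C(C)(C)C)c(OC)c1 | intermediate
5 | ethyl 2-hydroxy-3-[3-methoxy-4-(pivaloyloxy)phenyl]-3-oxopropanoate (racemic, not isolated) | CCOC(=O)C(O)C(=O)c1ccc(OC(=O)C(C)(C)C)c(OC)c1 | intermediate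
6 | ethyl 3-[3-methoxy-4-(pivaloyloxy)phenyl]-3-oxo-2-(pivaloyloxy)propanoate (racemic) | CCOC(=O)C(OC(=O)C(C)(C)C)C(=O)c1ccc(OC(=O)C(C)(C)C)c(OC)c1 | intermediate
7 | 2-methoxyresorcinol | COc1c(O)cccc1O | starting material
8 | [3-methoxy-4-(pivaloyloxy)benzoyl](pivaloyloxy)ketene (not isolated) | O=C=C(OC(=O)C(C)(C)C)C(=O)c1ccc(OC(=O)C(C)(C)C)c(OC)c1 | intermediate
9 | 1-(2,4-dihydroxy-3-methoxyphenyl)-3-[3-methoxy-4-(pivaloyloxy)phenyl]-1,3-dioxopropan-2-yl pivalate (racemic, not isolated) | COc1c(O)ccc(C(=O)C(OC(=O)C(C)(C)C)C(=O)c2ccc(OC(=O)C(C)(C)C)c(OC)c2)c1O | intermediate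
10 | 7-hydroxy-8-methoxy-2-[3-methoxy-4-(pivaloyloxy)phenyl]-4-oxo-4H-chromen-3-yl pivalate | COc1cc(-c2oc3c(OC)c(O)ccc3c(=O)c2OC(=O)C(C)(C)C)ccc1OC(=O)C(C)(C)C | intermediate
11 | 8-methoxy-2-[3-methoxy-4-(pivaloyloxy)phenyl]-4-oxo-7-(trifluoroacetoxy)-4H-chromen-3-yl pivalate (not isolated) | COc1cc(-c2oc3c(OC)c(OC(=O)C(F)(F)F)ccc3c(=O)c2OC(=O)C(C)(C)C)ccc1OC(=O)C(C)(C)C | intermediate
12 | 8-methoxy-2-[3-methoxy-4-(pivaloyloxy)phenyl]-4-oxo-5,7-bis(trifluoroacetoxy)-4H-chromen-3-yl pivalate (not isolated) | COc1cc(-c2oc3c(OC)c(OC(=O)C(F)(F)F)cc(OC(=O)C(F)(F)F)c3c(=O)c2OC(=O)C(C)(C)C)ccc1OC(=O)C(C)(C)C | intermediate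
13 | 5,7-dihydroxy-8-methoxy-2-[3-methoxy-4-(pivaloyloxy)phenyl]-4-oxo-4H-chromen-3-yl pivalate | COc1cc(-c2oc3c(OC)c(O)cc(O)c3c(=O)c2OC(=O)C(C)(C)C)ccc1OC(=O)C(C)(C)C | intermediate
14 | prenyl bromide | CC(C)=CCBr | starting material
15 | 5-hydroxy-8-methoxy-2-[3-methoxy-4-(pivaloyloxy)phenyl]-7-(3-methylbut-2-enyloxy)-4-oxo-4H-chromen-3-yl pivalate | COc1cc(-c2oc3c(OC)c(OCC=C(C)C)cc(O)c3c(=O)c2OC(=O)C(C)(C)C)ccc1OC(=O)C(C)(C)C | intermediate
16 | 3,5-dihydroxy-2-(4-hydroxy-3-methoxyphenyl)-8-methoxy-7-(3-methylbut-2-enyloxy)-4H-chromen-4-one | COc1cc(-c2oc3c(OC)c(OCC=C(C)C)cc(O)c3c(=O)c2O)ccc1O | target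

## Step count and risks
Total step count: 7.
Longest linear sequence: 7 steps (1 → 3 → 4 → 6 → 10 → 13 → 15 → 16).

**Step 4 (thermal [3+3] condensation) is the step most likely to fail.**
- Risk: a resorcinol is a weaker carbon nucleophile than phloroglucinol. An alpha-acyloxy keto ester is untested at 240 °C, and pivaloyl groups may scramble.
- Fallback: give up the one-step ring C synthesis and make the same 5-deoxyflavonol by the classical chalcone and Algar–Flynn–Oyamada sequence. That sequence behaves well here because the chalcone has no 6'-substituent. The fallback sets out from 7 and comes back at 10.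

Compound 7 is C-acetylated (Ac2O, BF3·OEt2, 80 °C) to 1-(2,4-dihydroxy-3-methoxyphenyl)ethanone F4. Benzyl bromide and K2CO3 in acetone alkylate only the non-chelated 4-OH to give 1-[4-(benzyloxy)-2-hydroxy-3-methoxyphenyl]ethanone F5. Claisen–Schmidt condensation with bought vanillin (KOH, EtOH) gives (E)-1-[4-(benzyloxy)-2-hydroxy-3-methoxyphenyl]-3-(4-hydroxy-3-methoxyphenyl)prop-2-en-1-one F6. H2O2 and NaOH in MeOH close it to 7-(benzyloxy)-3-hydroxy-2-(4-hydroxy-3-methoxyphenyl)-8-methoxy-4H-chromen-4-one F7. tBuCOCl in pyridine caps the 3-OH and 4'-OH to give 7-(benzyloxy)-8-methoxy-2-[3-methoxy-4-(pivaloyloxy)phenyl]-4-oxo-4H-chromen-3-yl pivalate F8. Hydrogenolysis (H2, Pd/C, EtOAc), harmless at this stage because no prenyl group is present yet, gives 10.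

**Step 5 (C5–H hydroxylation).**
- Risk: hot CF3CO2H and a trivalent iodine oxidant meet two anisole-type rings. The 3-O-pivalate may be exchanged or may tie up the metal.
- Fallback: invert the logic. Buy the 5-oxygen and add the 8-methoxy group late instead. The fallback sets out from 6 and comes back at 15.

Compound 6 is condensed thermally (Ph2O, 240 °C) with bought phloroglucinol, the best substrate for this condensation. This gives 5,7-dihydroxy-2-[3-methoxy-4-(pivaloyloxy)phenyl]-4-oxo-4H-chromen-3-yl pivalate F9. K2CO3 and 14 in acetone alkylate only the non-chelated 7-OH to give 5-hydroxy-2-[3-methoxy-4-(pivaloyloxy)phenyl]-7-(3-methylbut-2-enyloxy)-4-oxo-4H-chromen-3-yl pivalate F10.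

PhI(OAc)2 (2.2 equiv) in MeOH/(CF3)2CHOH then oxidises the free 5-phenol, with methanol attacking para to it at C8. This is an untested extension of the known oxidation of para-unsubstituted phenols to quinone monoketals. It gives 8,8-dimethoxy-2-[3-methoxy-4-(pivaloyloxy)phenyl]-7-(3-methylbut-2-enyloxy)-4,5-dioxo-5,8-dihydro-4H-chromen-3-yl pivalate F11. Na2S2O4 in aqueous THF reduces F11 with loss of one methoxy group and rearomatisation to 15.

**Step 3 (Chan rearrangement).**
- Risk: intermolecular Claisen condensation, attack on the aryl pivalate, and the lability of 5.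
- Fallback: replace the intramolecular acyl shift by an intermolecular crossed Claisen acylation. The fallback sets out from 1 and 2 and comes back at 6.

Compound 1 is pivaloylated at the phenol (tBuCOCl, aqueous NaOH, 0 °C, then acidification) to 3-methoxy-4-(pivaloyloxy)benzoic acid F1. SOCl2 in toluene at 60 °C turns this into 3-methoxy-4-(pivaloyloxy)benzoyl chloride F2. Separately, 2 and KO2CtBu in DMF give ethyl 2-(pivaloyloxy)acetate F3. F3 (2 equiv) is deprotonated with LiN(iPr)2 in THF at −78 °C, where its hindered acyl group suppresses its own acyl shift. C-acylation with F2 then gives 6 directly.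

## Further compounds
F1 | step 3 | 3-methoxy-4-(pivaloyloxy)benzoic acid | COc1cc(C(=O)O)ccc1OC(=O)C(C)(C)C
F2 | step 3 | 3-methoxy-4-(pivaloyloxy)benzoyl chloride | COc1cc(C(=O)Cl)ccc1OC(=O)C(C)(C)C
F3 | step 3 | ethyl 2-(pivaloyloxy)acetate | CCOC(=O)COC(=O)C(C)(C)C
F4 | step 4 | 1-(2,4-dihydroxy-3-methoxyphenyl)ethanone | CC(=O)c1ccc(O)c(OC)c1O
F5 | step 4 | 1-[4-(benzyloxy)-2-hydroxy-3-methoxyphenyl]ethanone | CC(=O)c1ccc(OCc2ccccc2)c(OC)c1O
F6 | step 4 | (E)-1-[4-(benzyloxy)-2-hydroxy-3-methoxyphenyl]-3-(4-hydroxy-3-methoxyphenyl)prop-2-en-1-one | COc1cc(/C=C/C(=O)c2ccc(OCc3ccccc3)c(OC)c2O)ccc1O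
F7 | step 4 | 7-(benzyloxy)-3-hydroxy-2-(4-hydroxy-3-methoxyphenyl)-8-methoxy-4H-chromen-4-one | COc1cc(-c2oc3c(OC)c(OCc4ccccc4)ccc3c(=O)c2O)ccc1O
F8 | step 4 | 7-(benzyloxy)-8-methoxy-2-[3-methoxy-4-(pivaloyloxy)phenyl]-4-oxo-4H-chromen-3-yl pivalate | COc1cc(-c2oc3c(OC)c(OCc4ccccc4)ccc3c(=O)c2OC(=O)C(C)(C)C)ccc1OC(=O)C(C)(C)C
F9 | step 5 | 5,7-dihydroxy-2-[3-methoxy-4-(pivaloyloxy)phenyl]-4-oxo-4H-chromen-3-yl pivalate | COc1cc(-c2oc3cc(O)cc(O)c3c(=O)c2OC(=O)C(C)(C)C)ccc1OC(=O)C(C)(C)C
F10 | step 5 | 5-hydroxy-2-[3-methoxy-4-(pivaloyloxy)phenyl]-7-(3-methylbut-2-enyloxy)-4-oxo-4H-chromen-3-yl pivalate | COc1cc(-c2oc3cc(OCC=C(C)C)cc(O)c3c(=O)c2OC(=O)C(C)(C)C)ccc1OC(=O)C(C)(C)C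
F11 | step 5 | 8,8-dimethoxy-2-[3-methoxy-4-(pivaloyloxy)phenyl]-7-(3-methylbut-2-enyloxy)-4,5-dioxo-5,8-dihydro-4H-chromen-3-yl pivalate | COc1cc(C2=C(OC(=O)C(C)(C)C)C(=O)C3=C(O2)C(OC)(OC)C(OCC=C(C)C)=CC3=O)ccc1OC(=O)C(C)(C)C
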